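## Structural features

The target is an aryl alkyl ether in which O7 of isofraxidin is bonded to C11 of a drimane sesquiterpene. Drimane numbering is used throughout: ring A is C1–C5 and C10, ring B is C5–C10, C11 sits on C9, C12 on C8, C13 and C14 on C4, C15 on C10, and β is the face of C15. The terpene half is a trans-fused decalin: ring B is a cyclohexenone (C6=O, C7=C8 bearing C12) and ring A carries the C4 gem-dimethyl group and an axial 3α-isovalerate. There are four stereocentres, (3R,5R,9R,10R). C9, C10 and C5 are contiguous around the quaternary C10, and C3 is separated from them by the quaternary C4. C11 lies on the α face, anti to C15 and pseudo-axial, which is not the thermodynamically preferred orientation. The fragile points are C9–H (γ to the C6 carbonyl and β to an aryloxide leaving group, so base can epimerise C9 or expel isofraxidin), C5–H, the ester, and the coumarin lactone and its C3=C4 bond, which tolerate neither hydride, strong base nor hydrogenation. The real difficulty is the all-carbon quaternary C10 in the absolute sense, combined with the kinetically set C9 next to it and with the C4 quaternary centre that hinders C3, C5 and C6. The plan exploits that C10 is the para carbon of a 4,4-disubstituted cyclohexa-2,5-dienone with enantiotopic arms C1=C2 and C4=C5. A C6 nucleophile on the chain C9–C8(C12)=C7–C6 adds to C5 and closes ring B; a nitro group at C6 later becomes the C6 ketone, already conjugated to C7=C8, which makes C9 the γ-position that accepts C11.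

## Logic of the disconnections

**28 to 26 and 27.** The O–C11 bond is cut. It is the only link between the two halves and leaves 27 as an unmodified commercial phenol. The forward step must substitute a β-branched primary carbon without base, because C9–H is vinylogously acidic and the aryloxide is a leaving group.

**26 to 25 and 4, and 25 to 24.** The C9–C11 bond is cut. C9 is the γ-carbon of the C6 enone, so it can act as a vinylogous nucleophile towards a one-carbon electrophile. This removes the contra-thermodynamic stereocentre and leaves an 11-nor enone. The forward step must enolise towards C9 (not C12 or C5), react at γ and not at α (C7), and approach anti to C15.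

**24 to 22 and 23, and 22 to 21.** The acyl C–O bond and the C3–H bond are cut. The axial alcohol is the product of equatorial hydride delivery to a 4,4-dimethyl-3-ketone in a trans-decalin. The reduction must distinguish the saturated C3 ketone from the hindered, conjugated C6 ketone.

**21 to 20 to 19 to 17.** C5 is returned to the cis configuration, C1=C2 is reinstated and the C6 ketone is traced back to a secondary allylic nitro group. The gain is that 17 is the product type of a Michael addition and still carries the second arm of a dienone. The forward steps must hydrogenate a disubstituted enone next to a trisubstituted one and equilibrate C5 to the trans fusion.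

**17 to 15.** The two C4–CH3 bonds are cut. While C1=C2 is present, C4 is the only enolisable position of the C3 ketone, so the methylation is regiospecific. The forward step must alkylate an enolate carbon while the more acidic nitro group is present as its nitronate.

**15 to 14.** The C5–C6 bond is cut. This opens ring B and turns C10 from a stereocentre into the prochiral para carbon of a dienone, so the absolute configuration comes from a catalyst acting on an achiral substrate. The forward step needs a Z C7=C8 bond and differentiation of two enantiotopic arms.

**14 to 13 to 12.** The C6–N bond and then the C6–Br bond are exchanged for C6–OH. The nitro group is introduced last so that the acidic Michael donor never meets base before the catalyst does. The substitution must keep the Z geometry and the primary position.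

**12 to 9, and 9 to 6 and 7.** The second ring C=C is removed, then the enone C=C and the bond from the quaternary carbon to the ring methylene are cut (Robinson annulation retron). This reduces the ring to 7 and an α-branched aldehyde. The dehydrogenation must tolerate an allylic alcohol and a trisubstituted alkene.

**6 to 5 to 3 and 4.** The α-methyl group is traced to an α-methylene group and this to 4. The aldehyde then becomes linear. The conjugate reduction must spare the trisubstituted alkene and the allylic acetate.

**3 to 1.** The aldehyde is traced to a remote trisubstituted alkene. The Z-configured C7=C8 unit with C12 is bought rather than made, which removes the weakest point of a ketone olefination route (poor Z-selectivity for a methyl ketone). The cleavage must select the electron-rich 6,7-alkene over the 2,3-alkene deactivated by the allylic acetate.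

## Other disconnections considered

**Alternative 1: intramolecular Diels–Alder.**
- **Cut:** C5–C10 and C8–C9, opening both rings of A2 (cis-fused methyl 3β,6-bis(tert-butyldimethylsilyloxy)-drim-6-en-11-oate) to the acyclic triene A1 (methyl (2Z,6S,8Z,10E)-6,9-bis(tert-butyldimethylsilyloxy)-3,7,7-trimethyldodeca-2,8,10-trienoate).
- **Forward key step:** heating A1 joins the 2-silyloxydiene C5=C6–C7=C8 to the Z-enoate C9=C10 across the four-atom tether C4–C1.
- **In its favour:**
  - Two C–C bonds, both rings and four stereocentres form in one step.
  - C11 is present from the start, and its anti relation to C15 follows stereospecifically from the Z-enoate. On this point it is better than the chosen plan, which adds C11 late in a separate γ-functionalisation.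
  - The gem-dimethyl group and the C3 oxygen need no enolate chemistry, also better.
  - The C6 oxygen emerges as a silyl enol ether that a Saegusa–Ito oxidation could turn directly into the 7-en-6-one.
- **Against it here:**
  - A1 needs three geometrically defined alkenes, and its C3 carbinol centre is the only source of absolute configuration, acting through a remote tether conformation.
  - The cycloaddition must bond a neopentylic diene terminus (C5 next to C4) to the fully substituted C10.
  - A2 as formulated has its C3 oxygen β, epimeric to the target, so an oxidation and axial reduction would be added.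
  - C5 must still be epimerised by base, at a stage where C9–H (α to the ester and γ to the C6 carbonyl) is more acidic than C5–H. The correction of C5 therefore threatens the axial C11.
- **Comparison:** the cis fusion and its later correction are equal in both plans. Alternative 1 is mechanistically substrate-controlled and pericyclic, the chosen plan catalyst-controlled and ionic. Alternative 1 should be shorter after its key step, but the synthesis of A1 is long, so overall step economy is expected to be similar. The chosen plan sets C9 last and kinetically, which Alternative 1 cannot do.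

**Alternative 2: verbenone as ring B, radical closure of ring A.**
- **Cut:** C3–C4, opening ring A of A5 (trans-fused 3β-hydroxy-11-(4-methoxybenzyloxy)-12-nor-drimane 8-ethylene ketal) to the aldehyde A4 (11-(4-methoxybenzyloxy)-12-nor-3,4-seco-drim-4(13)-en-3-al 8-ethylene ketal). Ring B, C5 and C10 of A4 are derived from (1R,5R)-verbenone A3 by conjugate addition at its β-carbon, α-alkylation and cyclobutane fragmentation.
- **Forward key step:** Fe(acac)3 (trivalent iron) and PhSiH3 transfer a hydrogen atom to the isopropenyl group; the tertiary C4 radical adds 6-exo to the aldehyde carbon C3.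
- **In its favour:**
  - The absolute configuration comes from the chiral pool, with no catalyst to optimise. This is more reliable than the chosen plan.
  - The trans fusion is in place before the cyclisation, so no C5 epimerisation is needed, also better.
  - The gem-dimethyl group and the C3 oxygen form in the same step.
  - C11 is present early with its configuration.
- **Against it here:**
  - A5 lacks C12, the C7=C8 bond and the C6 oxygen. A methyl addition to C8, a regioselective dehydration and an allylic C–H oxidation at C6 would be needed late.
  - The 3-hydroxyl of A5 is β and would have to be inverted.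
  - The route to A4 requires a conjugate addition to a hindered β,β-disubstituted enone beside the gem-dimethylcyclobutane, and control of C9 in the alkylation.
  - Radical addition to an aldehyde is reversible through β-scission of the alkoxy radical.
- **Comparison:** Alternative 2 is the better plan for absolute and ring-fusion stereocontrol. The chosen plan is better for ring B, which it delivers at the correct oxidation level (nitro to C6 ketone conjugated with C7=C8). Step economy favours the chosen plan because of the redox corrections Alternative 2 needs after cyclisation.

**Alternative 3: enantioselective quinone Diels–Alder.**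
- **Cut:** C1–C10 and C4–C5, opening ring A of A8 (cis-fused 3-(trimethylsilyloxy)-11-nor-drima-2,7-diene-6,9-dione) to 2,6-dimethyl-1,4-benzoquinone A6 and the diene A7 (trimethyl[(4-methylpenta-1,3-dien-3-yl)oxy]silane).
- **Forward key step:** a chiral Lewis acid such as the BINOL complex of TiCl2(O-i-Pr)2 (tetravalent titanium) joins A6 and A7.
- **In its favour:**
  - It is convergent: 14 of the 15 terpene carbons, the quaternary C10, the gem-dimethyl group, the C3 oxygen, the C6 ketone and C7=C8 with C12 arise in one step from two simple components. In speed of skeleton assembly it is clearly better than the chosen plan.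
  - The cis fusion is corrected by the same C5 epimerisation as in the chosen plan (equal).
  - Absolute control is catalytic in both (equal in principle).
- **Against it here:**
  - A7 has a fully substituted terminus with a Z-methyl group that disfavours the s-cis conformer, and it must bond through that terminus next to the forming quaternary C10.
  - The required regiochemistry puts the nucleophilic CMe2 terminus on the unsubstituted quinone carbon. A Lewis acid on the less hindered carbonyl activates the methyl-bearing carbon instead, so regio- and enantiocontrol for this pair are uncertain.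
  - A8 has a ketone at C9 where the target has CH–CH2OAr with 9β-H. A one-carbon homologation at a neopentylic carbonyl would be needed, followed by hydrogen delivery syn to C15, which is against the steric bias. In the chosen plan the carbon electrophile approaches anti to C15, which gives the required configuration directly.
  - Three carbonyl-level carbons (C3, C6, C9) must be differentiated.
- **Comparison:** Alternative 3 wins on step economy up to the bicycle. The chosen plan wins on the C9 stereocentre and on functional-group differentiation.

Key step: step 8

Remark on names: the key-step product lacks C11, C13 and C14 and is named here as an 11,13,14-trinor-drimane.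

Assumption: the sense of induction of the cinchona thiourea cannot be fixed on paper. The quinine-derived catalyst is written; the quinidine-derived pseudo-enantiomer would be used if the opposite arm were preferred.

## Route

Step 1
Reactants: 1 neryl acetate
Product: 3 (2Z)-3-methyl-6-oxohex-2-en-1-yl acetate, via 6,7-epoxide 2 (not isolated)
Conditions: mCPBA, CH2Cl2, 0 °C; then H5IO6, THF/H2O, 0 °C → rt
Reagents that add atoms: mCPBA, O=C(OO)c1cccc(Cl)c1
Why: Prilezhaev epoxidation selects the electron-rich 6,7-alkene over the 2,3-alkene deactivated by the allylic acetate, and periodic acid cleaves the epoxide through the diol to the aldehyde and acetone. The Z alkene of the future C7=C8 is untouched.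

Step 2
Reactants: 3 (2Z)-3-methyl-6-oxohex-2-en-1-yl acetate; 4 formaldehyde
Product: 5 (2Z)-3-methyl-5-methylidene-6-oxohex-2-en-1-yl acetate
Conditions: 4 (37% aq.), pyrrolidine (10 mol%), EtCO2H (10 mol%), i-PrOH, 45 °C
Reagents that add atoms: none
Why: Organocatalytic α-methylenation (Mannich condensation of the enamine with formaldehyde, then amine elimination) of a linear aldehyde. It supplies the carbon that becomes C15.

Step 3
Reactants: 5 (2Z)-3-methyl-5-methylidene-6-oxohex-2-en-1-yl acetate
Product: 6 (2Z)-3,5-dimethyl-6-oxohex-2-en-1-yl acetate (racemic)
Conditions: Hantzsch ester (diethyl 2,6-dimethyl-1,4-dihydropyridine-3,5-dicarboxylate), Bn2NH·CF3CO2H (10 mol%), THF, rt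
Reagents that add atoms: none
Why: Iminium-ion transfer hydrogenation: hydride adds to the methylene carbon of the activated enal only, leaving the trisubstituted alkene and the acetate. The new centre is formed racemic on purpose because it becomes the prochiral C10.

Step 4
Reactants: 6 (2Z)-3,5-dimethyl-6-oxohex-2-en-1-yl acetate; 7 but-3-en-2-one
Product: 9 4-[(2Z)-4-hydroxy-2-methylbut-2-en-1-yl]-4-methylcyclohex-2-en-1-one (racemic), via keto aldehyde 8 (not isolated)
Conditions: pyrrolidine, PhMe, 4 Å MS, rt; 7, 0 °C → rt; then KOH, MeOH/H2O, rt
Reagents that add atoms: none
Why: Robinson annulation in the Stork enamine mode: the enamine of the α-branched aldehyde adds to the enone, and hydroxide closes the ring by aldol condensation of the methyl ketone onto the aldehyde. The same base removes the acetate, so any aminolysis of the ester converges on the same alcohol.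

Step 5
Reactants: 9 4-[(2Z)-4-hydroxy-2-methylbut-2-en-1-yl]-4-methylcyclohex-2-en-1-one
Product: 12 4-[(2Z)-4-hydroxy-2-methylbut-2-en-1-yl]-4-methylcyclohexa-2,5-dien-1-one, via bis-silyl dienol ether 10 (not isolated), via dienone silyl ether 11 (not isolated)
Conditions: TMSOTf, Et3N, CH2Cl2, 0 °C; Pd(OAc)2 (1.1 equiv), MeCN, rt; then 1 M HCl, THF, 0 °C
Reagents that add atoms: none
Why: Saegusa–Ito oxidation: soft enolisation is possible only at the α′-methylene (the γ-carbon is quaternary), and Pd(OAc)2 (divalent palladium) converts the 2-silyloxydiene into the cross-conjugated dienone. The hydroxyl is masked as its silyl ether in the same operation, which is why this method is preferred to quinone or hypervalent iodine oxidants that would attack the allylic alcohol. The product is achiral.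

Step 6
Reactants: 12 4-[(2Z)-4-hydroxy-2-methylbut-2-en-1-yl]-4-methylcyclohexa-2,5-dien-1-one
Product: 13 4-[(2Z)-4-bromo-2-methylbut-2-en-1-yl]-4-methylcyclohexa-2,5-dien-1-one
Conditions: CBr4, PPh3, CH2Cl2, 0 °C
Reagents that add atoms: carbon tetrabromide, BrC(Br)(Br)Br
Why: Appel reaction: bromide displaces the alkoxyphosphonium group at the primary allylic carbon at low temperature, which keeps the Z geometry. The dienone is inert.

Step 7
Reactants: 13 4-[(2Z)-4-bromo-2-methylbut-2-en-1-yl]-4-methylcyclohexa-2,5-dien-1-one
Product: 14 4-methyl-4-[(2Z)-2-methyl-4-nitrobut-2-en-1-yl]cyclohexa-2,5-dien-1-one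
Conditions: AgNO2, Et2O, 0 °C → rt, dark
Reagents that add atoms: silver nitrite, [Ag+].[O-]N=O
Why: Victor Meyer reaction of a primary allylic bromide; the medium is non-basic, so the acidic product cannot cyclise before it meets the chiral catalyst. The nitro compound is separated from the nitrite ester and used at once.

Step 8
Reactants: 14 4-methyl-4-[(2Z)-2-methyl-4-nitrobut-2-en-1-yl]cyclohexa-2,5-dien-1-one
Product: 15 (5R,6R,10S)-6β-nitro-11,13,14-trinor-drima-1,7-dien-3-one, cis-fused (5β-H)
Conditions: 1-[3,5-bis(trifluoromethyl)phenyl]-3-[(8S,9S)-6′-methoxycinchonan-9-yl]thiourea (10 mol%), PhMe, 0 °C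
Reagents that add atoms: none
Why: The quinuclidine nitrogen removes a C6 proton of the allylic nitro group, the thiourea N–H pair and the ammonium ion hold the nitronate and the dienone carbonyl, C6 adds to C5 in an intramolecular Michael addition, and the C3 enolate is protonated at C4. The closest known reaction type is the organocatalytic desymmetrising intramolecular Michael addition of tethered carbon acids to 4,4-disubstituted cyclohexa-2,5-dienones. Ring B (C5–C6–C7–C8–C9–C10) closes in the 6-exo-trig mode. C10 becomes stereogenic because the chiral ion pair selects one of the two enantiotopic arms (catalyst control). C5 is set cis to C15 because the tether on C10 can reach C5 only from its own face (substrate geometry). C6 is set in the same transition state, remains epimerisable through the nitronate and is erased later. The step needs arm selectivity, attack through C6 and not C8 of the ambident allyl nitronate, and no uncatalysed background reaction: attack through C8 would give a four-membered ring, the Z alkene holds C6 within reach of C5, and a non-polar solvent at low temperature keeps free nitronate negligible. A second Michael addition to the remaining C1=C2 arm is geometrically impossible.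

Step 9
Reactants: 15 (5R,6R,10S)-6β-nitro-11,13,14-trinor-drima-1,7-dien-3-one
Product: 17 cis-fused (5β-H) 6-nitro-11-nor-drima-1,7-dien-3-one (C6 epimers), via 4-monomethyl compound 16 (not isolated)
Conditions: LiN(SiMe3)2 (2.2 equiv), THF/DMPU, −78 °C; MeI (1.1 equiv); LiN(SiMe3)2 (1.2 equiv), −78 °C; MeI (3 equiv), −78 → −30 °C; AcOH, −78 °C
Reagents that add atoms: iodomethane, CI
Why: Enolate alkylation of a nitronate–enolate dianion: the first equivalent of base parks the nitro group as its unreactive nitronate, and the second can only form the cross-conjugated C4 enolate because C2 is vinylic and C10 quaternary. C4 is methylated twice while the dianion cannot undergo retro-Michael cleavage. C5 and C10 are not touched, and C6 is re-protonated without consequence.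

Step 10
Reactants: 17 cis-fused 6-nitro-11-nor-drima-1,7-dien-3-one
Product: 19 cis-fused (5β-H) 11-nor-drima-1,7-diene-3,6-dione, via sodium nitronate 18 (not isolated)
Conditions: NaOMe, MeOH, 0 °C; then TiCl3, NH4OAc, H2O/THF, pH 5–6, rt
Reagents that add atoms: water, O
Why: Reductive Nef reaction: TiCl3 (trivalent titanium) reduces the nitronate to the imine, which hydrolyses in the buffer to the C6 ketone, now conjugated with C7=C8. The non-enolisable C3 enone and the alkene survive, and any oxime formed by nitronate O-methylation in step 9 converges on the same ketone.

Step 11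
Reactants: 19 cis-fused 11-nor-drima-1,7-diene-3,6-dione
Product: 20 cis-fused (5β-H) 11-nor-drim-7-ene-3,6-dione
Conditions: H2 (1 atm), RhCl(PPh3)3 (5 mol%), PhH/EtOH, rt
Reagents that add atoms: none
Why: Homogeneous hydrogenation with RhCl(PPh3)3 (monovalent rhodium) reduces the cis-disubstituted C1=C2 and leaves the trisubstituted C7=C8, as in the selective 1,2-hydrogenation of steroidal 1,4-dien-3-ones.

Step 12
Reactants: 20 cis-fused 11-nor-drim-7-ene-3,6-dione
Product: 21 trans-fused (5α-H) 11-nor-drim-7-ene-3,6-dione
Conditions: NaOMe (0.2 equiv), MeOH, rt
Reagents that add atoms: none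
Why: Base-mediated epimerisation through the C5 enolate of the C6 ketone gives the thermodynamically preferred trans-decalin of the 4,4,10-trimethyl system. The conjugated position of C7=C8 is the stable one under the same conditions.

Step 13
Reactants: 21 trans-fused 11-nor-drim-7-ene-3,6-dione
Product: 22 3α-hydroxy-11-nor-drim-7-en-6-one (5α-H)
Conditions: LiBH(s-Bu)3 (1.1 equiv), THF, −78 °C; H2O
Reagents that add atoms: none
Why: The bulky hydride attacks the C3 ketone along the equatorial trajectory (the axial one is blocked by the α-axial hydrogens at C1 and C5) and gives the axial 3α-alcohol. The C6 ketone is conjugated, β,β-disubstituted and flanked by C4 and C10, so it reacts more slowly.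

Step 14
Reactants: 22 3α-hydroxy-11-nor-drim-7-en-6-one; 23 3-methylbutanoyl chloride
Product: 24 3α-(3-methylbutanoyloxy)-11-nor-drim-7-en-6-one
Conditions: 23, pyridine, DMAP (cat.), CH2Cl2, 0 °C → rt
Reagents that add atoms: none
Why: Nucleophile-catalysed acylation of the hindered axial alcohol with retention at C3. The ester is installed before C9 becomes a base-sensitive stereocentre.

Step 15
Reactants: 24 3α-(3-methylbutanoyloxy)-11-nor-drim-7-en-6-one
Product: 25 3α-(3-methylbutanoyloxy)-6-(trimethylsilyloxy)-11-nor-drima-6,8-diene
Conditions: TMSCl, NaI, Et3N, MeCN, rt → 40 °C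
Reagents that add atoms: chlorotrimethylsilane, C[Si](C)(C)Cl
Why: Silyl dienol ether formation under equilibrating conditions (iodotrimethylsilane made in the flask, amine base). The α′ position C5 would give a strained tetrasubstituted enol ether beside C4, and the endocyclic trisubstituted C8=C9 is more stable than the exocyclic C8=C12 alternative, so the linear C6=C7–C8=C9 diene is expected. The ester is not enolised by the amine.

Step 16
Reactants: 25 3α-(3-methylbutanoyloxy)-6-(trimethylsilyloxy)-11-nor-drima-6,8-diene; 4 formaldehyde
Product: 26 11-hydroxy-3α-(3-methylbutanoyloxy)-drim-7-en-6-one with C11 α on C9 (9β-H)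
Conditions: 4 (37% aq.), Yb(OTf)3 (10 mol%), THF/H2O, 0 °C → rt
Reagents that add atoms: none
Why: Vinylogous Mukaiyama aldol reaction (hydroxymethylation) catalysed by Yb(OTf)3 (trivalent ytterbium): the silyl dienol ether reacts at its γ-carbon C9 and regenerates the conjugated enone. C11 enters axially on the α face, anti to the adjacent axial C15, which is the configuration of the target; the mild aqueous Lewis acid leaves the kinetic C9 centre and the ester alone.

Step 17
Reactants: 26 11-hydroxy-3α-(3-methylbutanoyloxy)-drim-7-en-6-one; 27 isofraxidin
Product: 28 (3R,5R,9R,10R)-11-[(6,8-dimethoxy-2-oxo-2H-chromen-7-yl)oxy]-6-oxodrim-7-en-3-yl 3-methylbutanoate (target)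
Conditions: 27, PPh3, DIAD, THF, 0 °C → rt
Reagents that add atoms: none
Why: Mitsunobu etherification: the acidic coumarin phenol is the pronucleophile and displaces the alkoxyphosphonium group at the primary C11. No stereocentre is involved, and the near-neutral medium avoids C9 epimerisation and vinylogous β-elimination.

## Compound list

1 | neryl acetate, (2Z)-3,7-dimethylocta-2,6-dien-1-yl acetate | CC(=O)OC/C=C(C)\CCC=C(C)C | starting material
2 | (2Z)-5-(3,3-dimethyloxiran-2-yl)-3-methylpent-2-en-1-yl acetate (racemic) | CC(=O)OC/C=C(C)\CCC1OC1(C)C | intermediate
3 | (2Z)-3-methyl-6-oxohex-2-en-1-yl acetate | CC(=O)OC/C=C(C)\CCC=O | intermediate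
4 | formaldehyde | C=O | starting material
5 | (2Z)-3-methyl-5-methylidene-6-oxohex-2-en-1-yl acetate | CC(=O)OC/C=C(C)\CC(=C)C=O | intermediate
6 | (2Z)-3,5-dimethyl-6-oxohex-2-en-1-yl acetate (racemic) | CC(=O)OC/C=C(C)\CC(C)C=O | intermediate
7 | but-3-en-2-one | CC(=O)C=C | starting material
8 | (2Z)-5-formyl-3,5-dimethyl-8-oxonon-2-en-1-yl acetate (racemic) | CC(=O)OC/C=C(C)\CC(C)(C=O)CCC(C)=O | intermediate
9 | 4-[(2Z)-4-hydroxy-2-methylbut-2-en-1-yl]-4-methylcyclohex-2-en-1-one (racemic) | CC1(C/C(C)=C\CO)CCC(=O)C=C1 | intermediate
10 | trimethyl({1-methyl-1-[(2Z)-2-methyl-4-(trimethylsilyloxy)but-2-en-1-yl]cyclohexa-2,4-dien-4-yl}oxy)silane, the 4-silyloxy-2,4-diene (racemic) | CC1(C/C(C)=C\CO[Si](C)(C)C)CC=C(O[Si](C)(C)C)C=C1 | intermediate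
11 | 4-methyl-4-[(2Z)-2-methyl-4-(trimethylsilyloxy)but-2-en-1-yl]cyclohexa-2,5-dien-1-one | CC1(C/C(C)=C\CO[Si](C)(C)C)C=CC(=O)C=C1 | intermediate
12 | 4-[(2Z)-4-hydroxy-2-methylbut-2-en-1-yl]-4-methylcyclohexa-2,5-dien-1-one | CC1(C/C(C)=C\CO)C=CC(=O)C=C1 | intermediate
13 | 4-[(2Z)-4-bromo-2-methylbut-2-en-1-yl]-4-methylcyclohexa-2,5-dien-1-one | CC1(C/C(C)=C\CBr)C=CC(=O)C=C1 | intermediate
14 | 4-methyl-4-[(2Z)-2-methyl-4-nitrobut-2-en-1-yl]cyclohexa-2,5-dien-1-one | CC1(C/C(C)=C\C[N+](=O)[O-])C=CC(=O)C=C1 | intermediate
15 | (5R,6R,10S)-6β-nitro-11,13,14-trinor-drima-1,7-dien-3-one, cis-fused; (4aS,8R,8aR)-4a,6-dimethyl-8-nitro-4a,5,8,8a-tetrahydronaphthalen-2(1H)-one | [O-][N+](=O)[C@@H]1C=C(C)C[C@@]2(C)C=CC(=O)C[C@@H]12 | intermediate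
16 | cis-fused (5β-H, 10β-CH3) 4-methyl-6-nitro-11,13-dinor-drima-1,7-dien-3-one, C4 and C6 epimers, present as its lithium nitronate | [O-][N+](=O)C1C=C(C)C[C@@]2(C)C=CC(=O)C(C)[C@@H]12 | intermediate
17 | cis-fused (5β-H, 10β-CH3) 6-nitro-11-nor-drima-1,7-dien-3-one, C6 epimers | [O-][N+](=O)C1C=C(C)C[C@@]2(C)C=CC(=O)C(C)(C)[C@@H]12 | intermediate
18 | sodium 6-aci-nitronate of 17 | [Na+].[O-][N+]([O-])=C1C=C(C)C[C@@]2(C)C=CC(=O)C(C)(C)[C@@H]12 | intermediate
19 | cis-fused (5β-H, 10β-CH3) 11-nor-drima-1,7-diene-3,6-dione | C1C(C)=CC(=O)[C@@H]2C(C)(C)C(=O)C=C[C@]12C | intermediate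
20 | cis-fused (5β-H, 10β-CH3) 11-nor-drim-7-ene-3,6-dione | C1C(C)=CC(=O)[C@@H]2C(C)(C)C(=O)CC[C@]12C | intermediate
21 | trans-fused (5α-H, 10β-CH3) 11-nor-drim-7-ene-3,6-dione | C1C(C)=CC(=O)[C@H]2C(C)(C)C(=O)CC[C@]12C | intermediate
22 | 3α-hydroxy-11-nor-drim-7-en-6-one (5α-H, 10β-CH3) | C1C(C)=CC(=O)[C@H]2C(C)(C)[C@H](O)CC[C@]12C | intermediate
23 | 3-methylbutanoyl chloride | CC(C)CC(Cl)=O | starting material
24 | 3α-(3-methylbutanoyloxy)-11-nor-drim-7-en-6-one (5α-H, 10β-CH3) | C1C(C)=CC(=O)[C@H]2C(C)(C)[C@H](OC(=O)CC(C)C)CC[C@]12C | intermediate
25 | 3α-(3-methylbutanoyloxy)-6-(trimethylsilyloxy)-11-nor-drima-6,8-diene (5α-H, 10β-CH3) | C1=C(C)C=C(O[Si](C)(C)C)[C@H]2C(C)(C)[C@H](OC(=O)CC(C)C)CC[C@]12C | intermediate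
26 | 11-hydroxy-3α-(3-methylbutanoyloxy)-drim-7-en-6-one (5α-H, 9β-H, 10β-CH3; C11 α) | OC[C@@H]1C(C)=CC(=O)[C@H]2C(C)(C)[C@H](OC(=O)CC(C)C)CC[C@]12C | intermediate
27 | isofraxidin, 7-hydroxy-6,8-dimethoxy-2H-chromen-2-one | COc1cc2ccc(=O)oc2c(OC)c1O | starting material
28 | (3R,5R,9R,10R)-11-[(6,8-dimethoxy-2-oxo-2H-chromen-7-yl)oxy]-6-oxodrim-7-en-3-yl 3-methylbutanoate | COc1cc2ccc(=O)oc2c(OC)c1OC[C@@H]1C(C)=CC(=O)[C@H]2C(C)(C)[C@H](OC(=O)CC(C)C)CC[C@]12C | target

## Step count and least certain steps

Total: 17 steps. Longest linear sequence: 17 steps, from 1 to 28. Compounds 4, 7, 23 and 27 are used as purchased.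

**Step 8 (key step).** The most likely failure is weak discrimination between the two enantiotopic arms, because a trace of adventitious base can trigger an uncatalysed cyclisation of the short tether. A second risk is drift of the β,γ-unsaturated nitro group into conjugation before it cyclises. The fallback changes the activation mode from hydrogen-bonded ion pairing to covalent catalysis. It sets out from 14 and returns at 15. A 9-amino(9-deoxy)epi-cinchona primary amine with a carboxylic acid co-catalyst would condense with the dienone carbonyl, so that the arm selection is made within a chiral iminium ion while the carboxylate shuttles the nitro proton. No new isolated compound arises (F0).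

**Step 7.** Silver may ionise the allylic bromide, which leads to allylic transposition and loss of the Z geometry, and the ambident nitrite may alkylate on oxygen. The fallback sets out from 12 and returns at 14. The alcohol would be acetylated (Ac2O, pyridine) to the dienone acetate F1, and F1 would be treated with NaNO2 and catalytic Pd(PPh3)4 (zerovalent palladium). The soft nitrogen terminus of nitrite attacks the primary end of the π-allyl complex. Isomerisation of the alkene would require a σ-complex at the fully substituted carbon and is therefore slow.

**Step 9.** The nitronate may be alkylated on oxygen, and the second methylation at the congested C4 may stop short. The fallback sets out from 15 and returns at 19. The reductive Nef reaction of step 10 would be applied first, giving the cis-fused trinor enedione F2. F2 would then be methylated twice with LiN(SiMe3)2 and MeI. This relies on alkylation being faster at the secondary C4 than at the tertiary C5, which lies between C4 and the quaternary C10. Any C5 epimer formed converges in step 12.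

**Step 16.** Carbon–carbon bond formation may occur at the unhindered α-carbon C7 instead of the neopentylic γ-carbon C9, and hydrolysis of the dienol ether may outrun its reaction with the aldehyde. The fallback replaces the aldol manifold by an irreversible cationic alkylation, the electrophile class with the strongest γ-preference. It sets out from 25 and returns at 26. 4-Methoxybenzyl chloromethyl ether with ZnBr2 in CH2Cl2 would give the C11 4-methoxybenzyl ether F3, and DDQ in wet CH2Cl2 would release the alcohol.

**Step 17.** Displacement at the β-branched C11 may be slow enough for β-elimination across C9–C11 to compete, since C9–H is vinylogously acidified, or for C9 to epimerise. The fallback forms the C9–C11 bond with the ether oxygen already in place, so no substitution at C11 is needed. It sets out from 27 and 25 and returns at 28. Isofraxidin would be converted with NaH and chloromethyl methyl sulfide into the methylthiomethyl ether F4, and SO2Cl2 would turn F4 into the chloromethyl ether F5. F5 with ZnBr2 would then alkylate 25 at C9 from the α face.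

## Further compounds

F0 | step 8 | none | none
F1 | step 7 | (2Z)-3-methyl-4-(1-methyl-4-oxocyclohexa-2,5-dien-1-yl)but-2-en-1-yl acetate | CC1(C/C(C)=C\COC(C)=O)C=CC(=O)C=C1
F2 | step 9 | cis-fused (5β-H, 10β-CH3) 11,13,14-trinor-drima-1,7-diene-3,6-dione | C1C(C)=CC(=O)[C@@H]2CC(=O)C=C[C@]12C
F3 | step 16 | 11-(4-methoxybenzyloxy)-3α-(3-methylbutanoyloxy)-drim-7-en-6-one (5α-H, 9β-H, 10β-CH3) | COc1ccc(COC[C@@H]2C(C)=CC(=O)[C@H]3C(C)(C)[C@H](OC(=O)CC(C)C)CC[C@]23C)cc1
F4 | step 17 | 6,8-dimethoxy-7-[(methylsulfanyl)methoxy]-2H-chromen-2-one | COc1cc2ccc(=O)oc2c(OC)c1OCSC
F5 | step 17 | 7-(chloromethoxy)-6,8-dimethoxy-2H-chromen-2-one | COc1cc2ccc(=O)oc2c(OC)c1OCCl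
A1 | alternative 1 | methyl (2Z,6S,8Z,10E)-6,9-bis(tert-butyldimethylsilyloxy)-3,7,7-trimethyldodeca-2,8,10-trienoate | COC(=O)/C=C(/C)CC[C@H](O[Si](C)(C)C(C)(C)C)C(C)(C)/C=C(O[Si](C)(C)C(C)(C)C)/C=C/C
A2 | alternative 1 | cis-fused methyl 3β,6-bis(tert-butyldimethylsilyloxy)-drim-6-en-11-oate (C11 α, C12 α) | COC(=O)[C@@H]1[C@H](C)C=C(O[Si](C)(C)C(C)(C)C)[C@@H]2C(C)(C)[C@@H](O[Si](C)(C)C(C)(C)C)CC[C@]12C
A3 | alternative 2 | (1R,5R)-verbenone, (1R,5R)-4,6,6-trimethylbicyclo[3.1.1]hept-3-en-2-one | CC1=CC(=O)[C@@H]2C[C@H]1C2(C)C
A4 | alternative 2 | 11-(4-methoxybenzyloxy)-12-nor-3,4-seco-drim-4(13)-en-3-al 8-ethylene ketal | C(OCc1ccc(OC)cc1)[C@@H]1C2(OCCO2)CC[C@@H](C(C)=C)[C@]1(C)CCC=O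
A5 | alternative 2 | trans-fused 3β-hydroxy-11-(4-methoxybenzyloxy)-12-nor-drimane 8-ethylene ketal | C(OCc1ccc(OC)cc1)[C@@H]1C2(OCCO2)CC[C@H]3C(C)(C)[C@@H](O)CC[C@]13C
A6 | alternative 3 | 2,6-dimethyl-1,4-benzoquinone | CC1=CC(=O)C=C(C)C1=O
A7 | alternative 3 | trimethyl[(4-methylpenta-1,3-dien-3-yl)oxy]silane | C=CC(O[Si](C)(C)C)=C(C)C
A8 | alternative 3 | cis-fused 3-(trimethylsilyloxy)-11-nor-drima-2,7-diene-6,9-dione | O=C1C(C)=CC(=O)[C@@H]2C(C)(C)C(O[Si](C)(C)C)=CC[C@]12C
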